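**Retrosynthetic overview**

1. Feature: the target is a trans-fused bicyclo[5.3.0]decane. Ring A is the cyclopentane C1(Me)–C2(OAc)–C3–C4(OH)(i-Pr)–C5(H); ring B is the cycloheptane C5–C6(O-veratroyl)–C7–C8(Me)–C9–C10(OH)–C1 with an oxirane on C8/C9. Because the two-carbon unit C8–C9 lies between C7 (next to oxygenated C6) and C10 (on quaternary C1), atoms C1, C5 and C10 can begin as a cyclopropane fused to ring A, with C6/C7 as a 1-silyloxyvinyl group on C5.
2. Key disconnection: C7–C8 and C9–C10, by rhodium-catalysed (5+2) cycloaddition of that vinylcyclopropane with 1-(trimethylsilyl)propyne. The silyl group stands in for the hydrogen of propyne so that the methyl-bearing carbon becomes C8 (a terminal alkyne would be expected to place its substituent on C9); it is removed afterwards by protodesilylation.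
3. Precursor: ring A comes from (S)-4-(tert-butyldimethylsilyloxy)cyclopent-2-enone (C2). The C1 methyl and a C5 bromide are installed, i-PrMgCl/CeCl3 adds anti to the silyloxy group (C4), the bromide becomes an acetyl group, and a hydroxyl-directed Simmons–Smith reaction from the C6 carbinol builds the cyclopropane anti to O2 and O4 (C1).
4. After the cycloaddition: C5 by protonation, C6 by O4-directed reduction, veratroylation, C10 oxidised by epoxide → selenoxide → chromate transposition, an Evans–Tishchenko reaction that sets C10 and acetylates O2, and last the trans oxirane by photochemical Z→E isomerisation of C8=C9 with oxygen transfer.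
5. Ring order: ring A, cyclopropane, ring B, oxirane.

Key step: step 11

Remark: the oxirane is built exactly as written in the SMILES, with C7 and C10 trans on the three-membered ring, (8R,9R). The locants C1–C10 defined above are used for all bicyclo[5.3.0]decanes, and their stereodescriptors refer to these locants.

**Route**

Step 1
Reactants: 1 (S)-4-(tert-butyldimethylsilyloxy)cyclopent-2-en-1-one
Product: 2 (3S,4S)-4-(tert-butyldimethylsilyloxy)-3-methyl-1-(trimethylsilyloxy)cyclopent-1-ene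
Conditions: MeMgBr, CuBr·SMe2 (5 mol%), TMSCl, THF, −78 °C
Reagents that add atoms: methylmagnesium bromide, C[Mg]Br; chlorotrimethylsilane, C[Si](C)(C)Cl
Why: Copper-catalysed conjugate addition with in situ silylation should deliver methyl anti to the silyloxy group and trap the regiodefined enolate; the new methine is removed again in step 2.

Step 2
Reactants: 2 (3S,4S)-4-(tert-butyldimethylsilyloxy)-3-methyl-1-(trimethylsilyloxy)cyclopent-1-ene
Product: 3 (S)-4-(tert-butyldimethylsilyloxy)-3-methylcyclopent-2-en-1-one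
Conditions: Pd(OAc)2 (10 mol%), O2 (1 atm), DMSO, 50 °C
Reagents that add atoms: none
Why: Saegusa–Ito oxidation (palladation of the silyl enol ether, β-hydride elimination from the methyl-bearing carbon) should return the enone with the methyl group on the β-carbon and leave the silyloxy stereocentre untouched.

Step 3
Reactants: 3 (S)-4-(tert-butyldimethylsilyloxy)-3-methylcyclopent-2-en-1-one
Product: 5 (S)-2-bromo-4-(tert-butyldimethylsilyloxy)-3-methylcyclopent-2-en-1-one, via 2,3-dibromo ketone 4 (not isolated)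
Conditions: Br2, CH2Cl2, 0 °C; then Et3N, 0 °C → rt
Reagents that add atoms: bromine, BrBr
Why: Bromine addition followed by amine-induced dehydrobromination is the standard α-bromination of a β-substituted cyclic enone.

Step 4
Reactants: 5 (S)-2-bromo-4-(tert-butyldimethylsilyloxy)-3-methylcyclopent-2-en-1-one
Product: 6 (1S,4S)-2-bromo-4-(tert-butyldimethylsilyloxy)-3-methyl-1-(propan-2-yl)cyclopent-2-en-1-ol
Conditions: i-PrMgCl, CeCl3, THF, −78 °C
Reagents that add atoms: isopropylmagnesium chloride, CC(C)[Mg]Cl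
Why: Organocerium 1,2-addition (little enolisation, reduction or halogen–metal exchange) to the 4-silyloxycyclopentenone should take place on the face anti to the silyloxy group, so the new hydroxyl is cis to OTBS and the carbinol carbon (later C4) is S.

Step 5
Reactants: 6 (1S,4S)-2-bromo-4-(tert-butyldimethylsilyloxy)-3-methyl-1-(propan-2-yl)cyclopent-2-en-1-ol
Product: 7 [(1S,4S)-2-bromo-4-(tert-butyldimethylsilyloxy)-3-methyl-1-(propan-2-yl)cyclopent-2-en-1-yl]oxy(triethyl)silane
Conditions: TESOTf, 2,6-lutidine, CH2Cl2, −78 → 0 °C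
Reagents that add atoms: triethylsilyl trifluoromethanesulfonate, CC[Si](CC)(CC)OS(=O)(=O)C(F)(F)F
Why: Silyl triflate silylation caps the hindered tertiary alcohol so that it cannot direct the zinc carbenoid of step 8 to the wrong face.

Step 6
Reactants: 7 [(1S,4S)-2-bromo-4-(tert-butyldimethylsilyloxy)-3-methyl-1-(propan-2-yl)cyclopent-2-en-1-yl]oxy(triethyl)silane; 8 N-methoxy-N-methylacetamide
Product: 10 1-[(3S,5S)-3-(tert-butyldimethylsilyloxy)-2-methyl-5-(propan-2-yl)-5-(triethylsilyloxy)cyclopent-1-en-1-yl]ethan-1-one, via alkenyllithium 9 (not isolated)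
Conditions: t-BuLi (2.1 equiv), THF, −78 °C; then 8, −78 → 0 °C
Reagents that add atoms: N-methoxy-N-methylacetamide 8, CON(C)C(C)=O
Why: Bromine–lithium exchange gives an alkenyllithium that the Weinreb amide acylates once, through a chelated tetrahedral intermediate, to the methyl ketone.

Step 7
Reactants: 10 1-[(3S,5S)-3-(tert-butyldimethylsilyloxy)-2-methyl-5-(propan-2-yl)-5-(triethylsilyloxy)cyclopent-1-en-1-yl]ethan-1-one
Product: 11 (1S)-1-[(3S,5S)-3-(tert-butyldimethylsilyloxy)-2-methyl-5-(propan-2-yl)-5-(triethylsilyloxy)cyclopent-1-en-1-yl]ethan-1-ol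
Conditions: (R)-2-methyl-CBS-oxazaborolidine (20 mol%), BH3·SMe2, THF, −20 °C
Reagents that add atoms: none
Why: Corey–Bakshi–Shibata reduction with the alkenyl group as the large and methyl as the small substituent should give the (S)-carbinol under reagent control.

Step 8
Reactants: 11 (1S)-1-[(3S,5S)-3-(tert-butyldimethylsilyloxy)-2-methyl-5-(propan-2-yl)-5-(triethylsilyloxy)cyclopent-1-en-1-yl]ethan-1-ol
Product: 12 (1S)-1-[(1R,2S,4S,5S)-4-(tert-butyldimethylsilyloxy)-5-methyl-2-(propan-2-yl)-2-(triethylsilyloxy)bicyclo[3.1.0]hexan-1-yl]ethan-1-ol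
Conditions: Et2Zn, CH2I2, CH2Cl2, 0 °C → rt
Reagents that add atoms: diiodomethane, ICI
Why: Hydroxyl-directed Simmons–Smith cyclopropanation (Furukawa conditions): with the carbinol C–H eclipsing the alkene to avoid A(1,3) strain with the ring methyl, the (S)-carbinol holds its zinc alkoxide over the face anti to both silyloxy groups, so methylene is delivered there and sets both ring-fusion carbons (later C1 and C5) with the new CH2 (later C10) trans to O2 and O4.

Step 9
Reactants: 12 (1S)-1-[(1R,2S,4S,5S)-4-(tert-butyldimethylsilyloxy)-5-methyl-2-(propan-2-yl)-2-(triethylsilyloxy)bicyclo[3.1.0]hexan-1-yl]ethan-1-ol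
Product: 13 1-[(1S,2S,4S,5S)-4-(tert-butyldimethylsilyloxy)-5-methyl-2-(propan-2-yl)-2-(triethylsilyloxy)bicyclo[3.1.0]hexan-1-yl]ethan-1-one
Conditions: Dess–Martin periodinane, NaHCO3, CH2Cl2, rt
Reagents that add atoms: none
Why: Dess–Martin oxidation converts the secondary cyclopropylcarbinol into the methyl ketone under buffered conditions that avoid cyclopropylcarbinyl ionisation.

Step 10
Reactants: 13 1-[(1S,2S,4S,5S)-4-(tert-butyldimethylsilyloxy)-5-methyl-2-(propan-2-yl)-2-(triethylsilyloxy)bicyclo[3.1.0]hexan-1-yl]ethan-1-one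
Product: 14 tert-butyl({1-[(1R,2S,4S,5S)-4-(tert-butyldimethylsilyloxy)-5-methyl-2-(propan-2-yl)-2-(triethylsilyloxy)bicyclo[3.1.0]hexan-1-yl]ethenyl}oxy)dimethylsilane
Conditions: TBSOTf, Et3N, CH2Cl2, 0 °C
Reagents that add atoms: tert-butyldimethylsilyl trifluoromethanesulfonate, CC(C)(C)[Si](C)(C)OS(=O)(=O)C(F)(F)F
Why: Soft enolisation with silyl triflate and amine can only go toward the methyl group, because the other α-carbon is quaternary, and gives the 1-silyloxyvinyl cyclopropane.

Step 11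
Reactants: 14 tert-butyl({1-[(1R,2S,4S,5S)-4-(tert-butyldimethylsilyloxy)-5-methyl-2-(propan-2-yl)-2-(triethylsilyloxy)bicyclo[3.1.0]hexan-1-yl]ethenyl}oxy)dimethylsilane; 15 trimethyl(prop-1-yn-1-yl)silane
Product: 16 (1S,2S,4S)-2,6-bis(tert-butyldimethylsilyloxy)-1,8-dimethyl-4-(propan-2-yl)-4-(triethylsilyloxy)-9-(trimethylsilyl)bicyclo[5.3.0]deca-5,8-diene
Conditions: [Rh(CO)2Cl]2 (5 mol%), 15 (3 equiv), 1,2-dichloroethane, 80 °C, sealed tube
Reagents that add atoms: trimethyl(prop-1-yn-1-yl)silane 15, CC#C[Si](C)(C)C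
Why: Monovalent rhodium binds the enol ether double bond and inserts into the adjacent cyclopropane bond C5–C10, giving a rhodacycle with an η3-allyl ligand (C5–C6–C7) and a primary alkyl ligand (C10); the alkyne then inserts at the allyl terminus C7 (forming C7–C8) and reductive elimination joins the alkenyl carbon C9 to C10. The closest known reaction is the [Rh(CO)2Cl]2-catalysed intermolecular (5+2) cycloaddition of heteroatom-substituted vinylcyclopropanes with alkynes, here extended to a ring-fused, fully substituted cyclopropane. Ring B is closed as a seven-membered ring by C(sp2)–C(sp3) reductive elimination from an eight-membered rhodacycle, a formal (5+2) cycloaddition. No stereocentre is created: C5 becomes sp2, and quaternary C1 from step 8 keeps both of its ring bonds and is carried over unchanged. Two selectivities are needed: cleavage of C5–C10 and not the ring-fusion bond C1–C5, secured because C5–C10 is the less substituted bond and the other cleavage would lead to a bridged ring with a bridgehead alkene; and the orientation of the alkyne, secured by the silyl group, which for steric and electronic reasons stays on the carbon bound to rhodium, away from the forming C7–C8 bond, so that the methyl-bearing carbon becomes C8 and the silylated carbon C9.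

Step 12
Reactants: 16 (1S,2S,4S)-2,6-bis(tert-butyldimethylsilyloxy)-1,8-dimethyl-4-(propan-2-yl)-4-(triethylsilyloxy)-9-(trimethylsilyl)bicyclo[5.3.0]deca-5,8-diene
Product: 17 (1S,2S,4S,5S)-2-(tert-butyldimethylsilyloxy)-1,8-dimethyl-4-(propan-2-yl)-4-(triethylsilyloxy)bicyclo[5.3.0]dec-8-en-6-one
Conditions: CF3CO2H (5 equiv), CH2Cl2, 0 °C; aq. NaHCO3
Reagents that add atoms: none
Why: Ipso-protodesilylation of the vinylsilane (protonation at C9 gives the tertiary β-silyl cation at C8, then loss of silicon) and protonolysis of the silyl enol ether should occur together; C5 should be protonated on the face anti to the angular methyl and the C4 silyloxy group, giving the trans ring fusion, which is also expected to be the more stable epimer (partial loss of the triethylsilyl group here is harmless, since step 13 removes it).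

Step 13
Reactants: 17 (1S,2S,4S,5S)-2-(tert-butyldimethylsilyloxy)-1,8-dimethyl-4-(propan-2-yl)-4-(triethylsilyloxy)bicyclo[5.3.0]dec-8-en-6-one
Product: 18 (1S,2S,4S,5S)-2-(tert-butyldimethylsilyloxy)-4-hydroxy-1,8-dimethyl-4-(propan-2-yl)bicyclo[5.3.0]dec-8-en-6-one
Conditions: HF·pyridine, pyridine, THF, 0 °C → rt
Reagents that add atoms: none
Why: Fluoride-mediated desilylation should remove the triethylsilyl ether before the neopentylic secondary TBS ether, under non-basic conditions that spare the β-hydroxy ketone from retro-aldol cleavage.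

Step 14
Reactants: 18 (1S,2S,4S,5S)-2-(tert-butyldimethylsilyloxy)-4-hydroxy-1,8-dimethyl-4-(propan-2-yl)bicyclo[5.3.0]dec-8-en-6-one
Product: 19 (1S,2S,4S,5R,6R)-2-(tert-butyldimethylsilyloxy)-1,8-dimethyl-4-(propan-2-yl)bicyclo[5.3.0]dec-8-ene-4,6-diol
Conditions: Me4NBH(OAc)3, MeCN/AcOH, −20 °C
Reagents that add atoms: none
Why: Hydroxyl-directed (Evans–Saksena) reduction: the alkoxyborohydride on O4, which is cis to C6 on ring A, should deliver hydride through a chair-like six-membered transition state to one face of C6 and give the 1,3-anti diol (6R).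

Step 15
Reactants: 19 (1S,2S,4S,5R,6R)-2-(tert-butyldimethylsilyloxy)-1,8-dimethyl-4-(propan-2-yl)bicyclo[5.3.0]dec-8-ene-4,6-diol; 20 3,4-dimethoxybenzoyl chloride
Product: 21 (1S,2S,4S,5R,6R)-2-(tert-butyldimethylsilyloxy)-4-hydroxy-1,8-dimethyl-4-(propan-2-yl)bicyclo[5.3.0]dec-8-en-6-yl 3,4-dimethoxybenzoate
Conditions: 20, DMAP, Et3N, CH2Cl2, rt
Reagents that add atoms: 3,4-dimethoxybenzoyl chloride 20, COc1ccc(C(Cl)=O)cc1OC
Why: DMAP-catalysed acylation should esterify only the secondary C6 hydroxyl, the tertiary C4 hydroxyl being inert; the ester also protects O6 through the oxidations that follow.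

Step 16
Reactants: 21 (1S,2S,4S,5R,6R)-2-(tert-butyldimethylsilyloxy)-4-hydroxy-1,8-dimethyl-4-(propan-2-yl)bicyclo[5.3.0]dec-8-en-6-yl 3,4-dimethoxybenzoate
Product: 22 (1S,2S,4S,5R,6R,8S,9R)-2-(tert-butyldimethylsilyloxy)-8,9-epoxy-4-hydroxy-1,8-dimethyl-4-(propan-2-yl)bicyclo[5.3.0]decan-6-yl 3,4-dimethoxybenzoate
Conditions: m-CPBA, NaHCO3, CH2Cl2, 0 °C
Reagents that add atoms: 3-chloroperbenzoic acid, OOC(=O)c1cccc(Cl)c1
Why: Prilezhaev epoxidation of the trisubstituted alkene is expected on the face anti to the angular methyl, but either cis-epoxide serves because C8 and C9 become sp2 again in step 18.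

Step 17
Reactants: 22 (1S,2S,4S,5R,6R,8S,9R)-2-(tert-butyldimethylsilyloxy)-8,9-epoxy-4-hydroxy-1,8-dimethyl-4-(propan-2-yl)bicyclo[5.3.0]decan-6-yl 3,4-dimethoxybenzoate
Product: 25 (1S,2S,4S,5R,6R,8S)-2-(tert-butyldimethylsilyloxy)-4,8-dihydroxy-1,8-dimethyl-4-(propan-2-yl)bicyclo[5.3.0]dec-9-en-6-yl 3,4-dimethoxybenzoate, via hydroxy selenide 23 (not isolated), via selenoxide 24 (not isolated)
Conditions: (PhSe)2, NaBH4, EtOH, rt → 60 °C; then 30% H2O2, THF, 0 °C → rt
Reagents that add atoms: none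
Why: Selenolate should open the oxirane by SN2 at the secondary C9, and the derived selenoxide can undergo syn-elimination only toward C10 because C8 carries no hydrogen, giving the tertiary allylic alcohol.

Step 18
Reactants: 25 (1S,2S,4S,5R,6R,8S)-2-(tert-butyldimethylsilyloxy)-4,8-dihydroxy-1,8-dimethyl-4-(propan-2-yl)bicyclo[5.3.0]dec-9-en-6-yl 3,4-dimethoxybenzoate
Product: 26 (1S,2S,4S,5R,6R)-2-(tert-butyldimethylsilyloxy)-4-hydroxy-1,8-dimethyl-10-oxo-4-(propan-2-yl)bicyclo[5.3.0]dec-8-en-6-yl 3,4-dimethoxybenzoate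
Conditions: pyridinium chlorochromate, NaOAc, 4 Å MS, CH2Cl2, rt
Reagents that add atoms: pyridinium chlorochromate, [O-][Cr](=O)(=O)Cl.c1cc[nH+]cc1
Why: Babler–Dauben oxidative transposition: the tertiary allylic chromate ester undergoes a [3,3] shift to C10 and is oxidised there, giving the enone with the C8=C9 double bond back in place and erasing the C8 configuration.

Step 19
Reactants: 26 (1S,2S,4S,5R,6R)-2-(tert-butyldimethylsilyloxy)-4-hydroxy-1,8-dimethyl-10-oxo-4-(propan-2-yl)bicyclo[5.3.0]dec-8-en-6-yl 3,4-dimethoxybenzoate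
Product: 27 (1S,2S,4S,5R,6R)-2,4-dihydroxy-1,8-dimethyl-10-oxo-4-(propan-2-yl)bicyclo[5.3.0]dec-8-en-6-yl 3,4-dimethoxybenzoate
Conditions: HF·pyridine, THF, rt
Reagents that add atoms: none
Why: Fluoride cleavage of the last silyl ether under acidic, non-basic conditions, so that the β-hydroxy ketone O2–C2–C1–C10=O is not exposed to retro-aldol conditions.

Step 20
Reactants: 27 (1S,2S,4S,5R,6R)-2,4-dihydroxy-1,8-dimethyl-10-oxo-4-(propan-2-yl)bicyclo[5.3.0]dec-8-en-6-yl 3,4-dimethoxybenzoate; 28 acetaldehyde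
Product: 29 (1R,2S,4S,5R,6R,8Z,10S)-2-acetoxy-4,10-dihydroxy-1,8-dimethyl-4-(propan-2-yl)bicyclo[5.3.0]dec-8-en-6-yl 3,4-dimethoxybenzoate
Conditions: CH3CHO (5 equiv), SmI2 (30 mol%), THF, −10 °C
Reagents that add atoms: acetaldehyde 28, CC=O
Why: Evans–Tishchenko reaction: the samarium-bound hemiacetal formed from the C2 hydroxyl and acetaldehyde should transfer its hydride intramolecularly to the C10 face on the side of O2 (1,3-anti, 10S in 29), so that one step sets C10, turns O2 into the acetate and leaves O10 free.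

Step 21
Reactants: 29 (1R,2S,4S,5R,6R,8Z,10S)-2-acetoxy-4,10-dihydroxy-1,8-dimethyl-4-(propan-2-yl)bicyclo[5.3.0]dec-8-en-6-yl 3,4-dimethoxybenzoate
Product: 31 (1R,2S,4S,5R,6R,8R,9R,10R)-2-acetoxy-8,9-epoxy-4,10-dihydroxy-1,8-dimethyl-4-(propan-2-yl)bicyclo[5.3.0]decan-6-yl 3,4-dimethoxybenzoate, via E-alkene 30 (not isolated)
Conditions: hν (254 nm), PhCO2Me, Et2O, −78 °C; then dimethyldioxirane, acetone, −78 °C, dark; then Me2S
Reagents that add atoms: dimethyldioxirane, CC1(C)OO1
Why: Proposed new method: singlet sensitisation by the aromatic ester (exciplex, twisting about C8=C9) should populate, at −78 °C, the strained E-cycloheptene 30, which should not revert thermally at that temperature, and dimethyldioxirane added in the dark should then transfer oxygen in a concerted, stereospecific step to the one exposed face of this pyramidalised alkene far faster than to the unstrained Z-alkene, so that C7 and C10 end up trans on the oxirane; the closest known reactions are the benzoate-sensitised Z→E photoisomerisation of cycloheptene with low-temperature trapping of the E-isomer and the retentive peracid or dioxirane epoxidation of E-cyclooctene, and C8 and C9 are set together by the twist sense of the E-alkene, the (8R,9R)-oxirane arising from the twist with a positive C7–C8–C9–C10 torsion.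

**Compound list**

1 | (S)-4-(tert-butyldimethylsilyloxy)cyclopent-2-en-1-one | O=C1C=C[C@@H](O[Si](C)(C)C(C)(C)C)C1 | starting material
2 | (3S,4S)-4-(tert-butyldimethylsilyloxy)-3-methyl-1-(trimethylsilyloxy)cyclopent-1-ene | C[C@H]1C=C(O[Si](C)(C)C)C[C@@H]1O[Si](C)(C)C(C)(C)C | intermediate
3 | (S)-4-(tert-butyldimethylsilyloxy)-3-methylcyclopent-2-en-1-one | O=C1C=C(C)[C@@H](O[Si](C)(C)C(C)(C)C)C1 | intermediate
4 | (4S)-2,3-dibromo-4-(tert-butyldimethylsilyloxy)-3-methylcyclopentan-1-one (C2, C3 undefined) | O=C1C(Br)C(C)(Br)[C@@H](O[Si](C)(C)C(C)(C)C)C1 | intermediate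
5 | (S)-2-bromo-4-(tert-butyldimethylsilyloxy)-3-methylcyclopent-2-en-1-one | O=C1C(Br)=C(C)[C@@H](O[Si](C)(C)C(C)(C)C)C1 | intermediate
6 | (1S,4S)-2-bromo-4-(tert-butyldimethylsilyloxy)-3-methyl-1-(propan-2-yl)cyclopent-2-en-1-ol | CC1=C(Br)[C@@](O)(C(C)C)C[C@@H]1O[Si](C)(C)C(C)(C)C | intermediate
7 | [(1S,4S)-2-bromo-4-(tert-butyldimethylsilyloxy)-3-methyl-1-(propan-2-yl)cyclopent-2-en-1-yl]oxy(triethyl)silane | CC1=C(Br)[C@@](O[Si](CC)(CC)CC)(C(C)C)C[C@@H]1O[Si](C)(C)C(C)(C)C | intermediate
8 | N-methoxy-N-methylacetamide | CON(C)C(C)=O | starting material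
9 | alkenyllithium from 7 (lithium in place of bromine) | [Li]C1=C(C)[C@@H](O[Si](C)(C)C(C)(C)C)C[C@]1(O[Si](CC)(CC)CC)C(C)C | intermediate
10 | 1-[(3S,5S)-3-(tert-butyldimethylsilyloxy)-2-methyl-5-(propan-2-yl)-5-(triethylsilyloxy)cyclopent-1-en-1-yl]ethan-1-one | CC(=O)C1=C(C)[C@@H](O[Si](C)(C)C(C)(C)C)C[C@]1(O[Si](CC)(CC)CC)C(C)C | intermediate
11 | (1S)-1-[(3S,5S)-3-(tert-butyldimethylsilyloxy)-2-methyl-5-(propan-2-yl)-5-(triethylsilyloxy)cyclopent-1-en-1-yl]ethan-1-ol | C[C@H](O)C1=C(C)[C@@H](O[Si](C)(C)C(C)(C)C)C[C@]1(O[Si](CC)(CC)CC)C(C)C | intermediate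
12 | (1S)-1-[(1R,2S,4S,5S)-4-(tert-butyldimethylsilyloxy)-5-methyl-2-(propan-2-yl)-2-(triethylsilyloxy)bicyclo[3.1.0]hexan-1-yl]ethan-1-ol | C[C@H](O)[C@@]12C[C@]1(C)[C@@H](O[Si](C)(C)C(C)(C)C)C[C@]2(O[Si](CC)(CC)CC)C(C)C | intermediate
13 | 1-[(1S,2S,4S,5S)-4-(tert-butyldimethylsilyloxy)-5-methyl-2-(propan-2-yl)-2-(triethylsilyloxy)bicyclo[3.1.0]hexan-1-yl]ethan-1-one | CC(=O)[C@@]12C[C@]1(C)[C@@H](O[Si](C)(C)C(C)(C)C)C[C@]2(O[Si](CC)(CC)CC)C(C)C | intermediate
14 | tert-butyl({1-[(1R,2S,4S,5S)-4-(tert-butyldimethylsilyloxy)-5-methyl-2-(propan-2-yl)-2-(triethylsilyloxy)bicyclo[3.1.0]hexan-1-yl]ethenyl}oxy)dimethylsilane | C=C(O[Si](C)(C)C(C)(C)C)[C@@]12C[C@]1(C)[C@@H](O[Si](C)(C)C(C)(C)C)C[C@]2(O[Si](CC)(CC)CC)C(C)C | intermediate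
15 | trimethyl(prop-1-yn-1-yl)silane | CC#C[Si](C)(C)C | starting material
16 | (1S,2S,4S)-2,6-bis(tert-butyldimethylsilyloxy)-1,8-dimethyl-4-(propan-2-yl)-4-(triethylsilyloxy)-9-(trimethylsilyl)bicyclo[5.3.0]deca-5,8-diene | CC(C)(C)[Si](C)(C)OC1=C2[C@@](O[Si](CC)(CC)CC)(C(C)C)C[C@H](O[Si](C)(C)C(C)(C)C)[C@@]2(C)CC([Si](C)(C)C)=C(C)C1 | intermediate
17 | (1S,2S,4S,5S)-2-(tert-butyldimethylsilyloxy)-1,8-dimethyl-4-(propan-2-yl)-4-(triethylsilyloxy)bicyclo[5.3.0]dec-8-en-6-one | O=C1CC(C)=CC[C@]2(C)[C@@H](O[Si](C)(C)C(C)(C)C)C[C@](O[Si](CC)(CC)CC)(C(C)C)[C@@H]12 | intermediate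
18 | (1S,2S,4S,5S)-2-(tert-butyldimethylsilyloxy)-4-hydroxy-1,8-dimethyl-4-(propan-2-yl)bicyclo[5.3.0]dec-8-en-6-one | O=C1CC(C)=CC[C@]2(C)[C@@H](O[Si](C)(C)C(C)(C)C)C[C@](O)(C(C)C)[C@@H]12 | intermediate
19 | (1S,2S,4S,5R,6R)-2-(tert-butyldimethylsilyloxy)-1,8-dimethyl-4-(propan-2-yl)bicyclo[5.3.0]dec-8-ene-4,6-diol | O[C@@H]1CC(C)=CC[C@]2(C)[C@@H](O[Si](C)(C)C(C)(C)C)C[C@](O)(C(C)C)[C@@H]12 | intermediate
20 | 3,4-dimethoxybenzoyl chloride | COc1ccc(C(Cl)=O)cc1OC | starting material
21 | (1S,2S,4S,5R,6R)-2-(tert-butyldimethylsilyloxy)-4-hydroxy-1,8-dimethyl-4-(propan-2-yl)bicyclo[5.3.0]dec-8-en-6-yl 3,4-dimethoxybenzoate | COc1ccc(C(=O)O[C@@H]2CC(C)=CC[C@]3(C)[C@@H](O[Si](C)(C)C(C)(C)C)C[C@](O)(C(C)C)[C@@H]23)cc1OC | intermediate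
22 | (1S,2S,4S,5R,6R,8S,9R)-2-(tert-butyldimethylsilyloxy)-8,9-epoxy-4-hydroxy-1,8-dimethyl-4-(propan-2-yl)bicyclo[5.3.0]decan-6-yl 3,4-dimethoxybenzoate (cis-epoxide, expected major face) | COc1ccc(C(=O)O[C@@H]2C[C@]3(C)O[C@@H]3C[C@]4(C)[C@@H](O[Si](C)(C)C(C)(C)C)C[C@](O)(C(C)C)[C@@H]24)cc1OC | intermediate
23 | (8S,9S)-8-hydroxy-9-(phenylselanyl) compound from 22 | COc1ccc(C(=O)O[C@@H]2C[C@](C)(O)[C@@H]([Se]c4ccccc4)C[C@]3(C)[C@@H](O[Si](C)(C)C(C)(C)C)C[C@](O)(C(C)C)[C@@H]23)cc1OC | intermediate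
24 | selenoxide of 23 | COc1ccc(C(=O)O[C@@H]2C[C@](C)(O)[C@@H]([Se](=O)c4ccccc4)C[C@]3(C)[C@@H](O[Si](C)(C)C(C)(C)C)C[C@](O)(C(C)C)[C@@H]23)cc1OC | intermediate
25 | (1S,2S,4S,5R,6R,8S)-2-(tert-butyldimethylsilyloxy)-4,8-dihydroxy-1,8-dimethyl-4-(propan-2-yl)bicyclo[5.3.0]dec-9-en-6-yl 3,4-dimethoxybenzoate | COc1ccc(C(=O)O[C@@H]2C[C@](C)(O)C=C[C@]3(C)[C@@H](O[Si](C)(C)C(C)(C)C)C[C@](O)(C(C)C)[C@@H]23)cc1OC | intermediate
26 | (1S,2S,4S,5R,6R)-2-(tert-butyldimethylsilyloxy)-4-hydroxy-1,8-dimethyl-10-oxo-4-(propan-2-yl)bicyclo[5.3.0]dec-8-en-6-yl 3,4-dimethoxybenzoate | COc1ccc(C(=O)O[C@@H]2CC(C)=CC(=O)[C@]3(C)[C@@H](O[Si](C)(C)C(C)(C)C)C[C@](O)(C(C)C)[C@@H]23)cc1OC | intermediate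
27 | (1S,2S,4S,5R,6R)-2,4-dihydroxy-1,8-dimethyl-10-oxo-4-(propan-2-yl)bicyclo[5.3.0]dec-8-en-6-yl 3,4-dimethoxybenzoate | COc1ccc(C(=O)O[C@@H]2CC(C)=CC(=O)[C@]3(C)[C@@H](O)C[C@](O)(C(C)C)[C@@H]23)cc1OC | intermediate
28 | acetaldehyde | CC=O | starting material
29 | (1R,2S,4S,5R,6R,8Z,10S)-2-acetoxy-4,10-dihydroxy-1,8-dimethyl-4-(propan-2-yl)bicyclo[5.3.0]dec-8-en-6-yl 3,4-dimethoxybenzoate | COc1ccc(C(=O)O[C@@H]2C/C(C)=C\[C@H](O)[C@]3(C)[C@@H](OC(C)=O)C[C@](O)(C(C)C)[C@@H]23)cc1OC | intermediate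
30 | (8E)-isomer of 29 (strained E-cycloheptene) | COc1ccc(C(=O)O[C@@H]2C/C(C)=C/[C@H](O)[C@]3(C)[C@@H](OC(C)=O)C[C@](O)(C(C)C)[C@@H]23)cc1OC | intermediate
31 | (1R,2S,4S,5R,6R,8R,9R,10R)-2-acetoxy-8,9-epoxy-4,10-dihydroxy-1,8-dimethyl-4-(propan-2-yl)bicyclo[5.3.0]decan-6-yl 3,4-dimethoxybenzoate (CNP0197096.4) | COc1ccc(C(=O)O[C@@H]2C[C@@]3(C)O[C@@H]3[C@H](O)[C@]3(C)[C@@H](OC(C)=O)C[C@](O)(C(C)C)[C@@H]23)cc1OC | target

**Step count and risks**

Total step count: 21. Longest linear sequence: 21 steps (from 1).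

Steps most likely to fail:

Step 21 (trans oxirane). The E-alkene may relax back to the Z-alkene before oxygen is transferred, and the veratroyl chromophore may take up much of the light. The excited alkene may also relax into the other twist sense: the trans ring fusion fixes the sign of the C10–C1–C5–C6 torsion and may favour the twist with a negative C7–C8–C9–C10 torsion, whose oxidation would give the (8S,9S)-oxirane instead of the target. Fallback, setting out from 29 and coming back at 31: the sensitised isomerisation is run in a closed-loop flow photoreactor in which the irradiated solution passes continuously over silica loaded with AgNO3, which retains only the strained E-alkene as its silver nitrate complex F1 and so drives the photostationary mixture forward. The twist diastereomers of F1 can be separated at this stage. The wanted one is freed with cold aqueous NaCl to give 30, which is oxidised at once with m-CPBA or dimethyldioxirane at low temperature to 31. Capture of E-cycloheptenes as silver nitrate complexes and peracid epoxidation of strained E-cycloalkenes are both known operations.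

Step 11 (cycloaddition). Coordination and bond insertion at the crowded C5 may be slow, the vinylcyclopropane may rearrange to a cyclopentene, or the internal silyl alkyne may insert sluggishly or with eroded orientation. Fallback, setting out from 13 and coming back at 18, with the alkyne tethered through silicon to O2 so that the step is intramolecular and the silicon-bearing carbon is forced onto C10. Both silyl ethers of 13 are removed (HF·pyridine) to give the diol ketone F2. Its secondary hydroxyl is silylated with chlorodi(propan-2-yl)(prop-1-yn-1-yl)silane and imidazole to the alkynylsilyl ether F3. TMSOTf/Et3N gives the bis(trimethylsilyl) compound F4 (enol ether and C4 ether). [Rh(CO)2Cl]2 converts F4 into the cyclic alkenylsiloxane F5. Buffered TBAF cleaves the enol ether, the C4 ether and the ring C9–Si bond (protodesilylation of an alkenyl alkoxysilane) to the dihydroxy ketone F6. Silylation of its secondary hydroxyl (TBSCl, imidazole) gives 18.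

Step 20 (Evans–Tishchenko reaction). Hydride transfer to the neopentylic ketone may be slow, the samarium alkoxide may undergo retro-aldol cleavage of C1–C2, or the acetyl group may migrate from O2 to O10. Fallback, setting out from 27 and coming back at 29: the C2 hydroxyl is acetylated (Ac2O, DMAP, pyridine) to the keto acetate F7. The C10 ketone is then reduced under reagent control by Corey–Bakshi–Shibata reduction, using (R)-2-methyl-CBS-oxazaborolidine if quaternary C1 acts as the large group and its antipode if the alkenyl side does, to give 29.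

**Further compounds**

F1 | step 21 | silver nitrate complex of the E-alkene 30 | COc1ccc(C(=O)O[C@@H]2C/C(C)=C/[C@H](O)[C@]3(C)[C@@H](OC(C)=O)C[C@](O)(C(C)C)[C@@H]23)cc1OC.[Ag+].[O-][N+](=O)[O-]
F2 | step 11 | 1-[(1S,2S,4S,5S)-2,4-dihydroxy-5-methyl-2-(propan-2-yl)bicyclo[3.1.0]hexan-1-yl]ethan-1-one | CC(=O)[C@@]12C[C@]1(C)[C@@H](O)C[C@]2(O)C(C)C
F3 | step 11 | O2-[di(propan-2-yl)(prop-1-yn-1-yl)silyl] ether of F2 | CC(=O)[C@@]12C[C@]1(C)[C@@H](O[Si](C(C)C)(C(C)C)C#CC)C[C@]2(O)C(C)C
F4 | step 11 | trimethylsilyl enol ether and C4 trimethylsilyl ether of F3 | C=C(O[Si](C)(C)C)[C@@]12C[C@]1(C)[C@@H](O[Si](C(C)C)(C(C)C)C#CC)C[C@]2(O[Si](C)(C)C)C(C)C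
F5 | step 11 | tethered cycloadduct, cyclic alkenylsiloxane O2–Si(i-Pr)2–C9 | CC(C)[Si]1(C(C)C)O[C@H]2C[C@](O[Si](C)(C)C)(C(C)C)C3=C(O[Si](C)(C)C)CC(C)=C1C[C@]23C
F6 | step 11 | (1S,2S,4S,5S)-2,4-dihydroxy-1,8-dimethyl-4-(propan-2-yl)bicyclo[5.3.0]dec-8-en-6-one | O=C1CC(C)=CC[C@]2(C)[C@@H](O)C[C@](O)(C(C)C)[C@@H]12
F7 | step 20 | (1S,2S,4S,5R,6R)-2-acetoxy-4-hydroxy-1,8-dimethyl-10-oxo-4-(propan-2-yl)bicyclo[5.3.0]dec-8-en-6-yl 3,4-dimethoxybenzoate | COc1ccc(C(=O)O[C@@H]2CC(C)=CC(=O)[C@]3(C)[C@@H](OC(C)=O)C[C@](O)(C(C)C)[C@@H]23)cc1OC
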